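At early times the isomer of the product appears at 9.13 mM h⁻¹ in the alder run and at 9.40 mM h⁻¹ in the maple run. These readings are about equal, although c(starting material) was 0.034 M in alder and 0.075 M in maple, while c(other conformer) was 0.050 M in both.

| flask | starting material | other conformer | catalyst | added ligand | remark | time |
|---|---|---|---|---|---|---|
| alder | 0.034 M | 0.050 M | 0.10 mM | 56 µM | run made earlier |  |
| maple | 0.075 M | 0.050 M | 0.10 mM | 56 µM | run made earlier |  |
| flask | 0.050 M | 0.0500 M | 0.10 mM | 56 µM |  | 30 h |

| run | time / h | target / % | isomer of the product / % |
|---|---|---|---|
| alder | 1.50 | 3.5 | 16.3 |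
| alder | 5.00 | 5.8 | 39.6 |
| alder | 8.00 | 7.2 | 47.4 |
| alder | 12.0 | 11.5 | 52.6 |
| alder | 20.0 | 12.5 | 58.6 |
| maple | 1.33 | 1.0 | 10.0 |
| maple | 2.50 | 3.5 | 18.5 |
| maple | 5.00 | 7.0 | 28.9 |
| maple | 10.0 | 10.8 | 35.8 |
| maple | 20.0 | 15.4 | 46.7 |

(each reading ± 1 percentage point)
- a reading or a percentage of target counts all its forms, free or not
1. share of target in target plus isomer of the product at 10 min
2. share of target in target plus isomer of the product at 2.0 h
3. share of target in target plus isomer of the product at 30 h
4. which of target and isomer of the product there is more of at 30 h

Two chemists dispute the flask. The first holds that the catalyst splits the material in a fixed ratio: the first readings of both runs, pooled, give a target share of 14.6%, and she keeps that share throughout. The second points to the late stretches, after 8.00 h in the alder run and after 10.0 h in the maple run, where the pooled target share of what was newly made is 30.9%, more than the early share. He says “selectivity drifts toward target with time”. His forecast is 13% at 10 min, 15% at 2.0 h and 24% at 30 h, with isomer of the product ahead.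

My own reckoning takes the early rate as pseudo-first-order in other conformer. The stock half-life, the time in which the charged other conformer halves at that rate, is then 3.74 h. The time 2.0 h is shorter than this, so the first chemist should hold early. The time 30 h is 8.02 half-lives, so the second should hold late. I expect a share between 14.6% and 30.9%, both under one half, and I give no single figure.

The flask gives 10.9%, 13.0% and 20.7%, with isomer of the product ahead at 57.4% against 15.0%. The forecast stands. The fixed split fails at 30 h, but it has its region: inside one stock half-life her figure stood above the flask's share by 3.7 percentage points at 10 min and by 1.6 points at 2.0 h, and at 30 h it stood below by 6.1 points.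

    starting material ⇌ other conformer (K = 0.460, k = 0.0247 h⁻¹)
    starting material + catalyst → catalyst + target (k = 405 M⁻¹ h⁻¹)
    catalyst + other conformer → catalyst + isomer of the product (k = 3360 M⁻¹ h⁻¹)
    target → over-reaction product (k = 0.0271 h⁻¹)
    catalyst + added ligand ⇌ idle complex A, settled at all times (K = 18000 M⁻¹)
    catalyst + target ⇌ idle complex B (K = 56.5 M⁻¹, k = 1.43 M⁻¹ h⁻¹)

In the flask, catalyst turned other conformer into isomer of the product first: at 15.0 h, 4.01 stock half-lives, other conformer stood at 3.99% of both charges, with isomer at 49.5% and target at 13.2%. Later the half-life reckons 0.385% of the other conformer's charge for 30 h, yet 4.1% stood there beside 33% of the starting material's charge, while starting material still passed to other conformer and to target.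

Take the neighbour flask with catalyst 2.5 × 10⁻⁵ M, a quarter of the charge: scaling inversely with catalyst gives a stock half-life of 15.0 h, so 30 h is twice that, leaving 25.0% of the other conformer's charge. The computed neighbour holds 28% of that charge, and its share goes from 10.8% to 14.2%.

(The readings stem from a simulated flask with made-up constants, noise included.)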